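You read these flasks at 25 h, so what you must reckon is how much of that time the reaction spends at its steady pace.

- alder: electrophile 0.55 M; free base 0.500 equiv; solid nucleophile 1.00 equiv; time 25 h
- maple: electrophile 0.55 M; free base 0.750 equiv; solid nucleophile 1.00 equiv; time 25 h

    electrophile + nucleophile → acid set free + target (k1 = 0.747 /M/h)
    nucleophile + acid set free ⇌ protonated nucleophile, settled at all times (K2 = 3310 /M)
    acid set free + free base ⇌ salt of the base (K3 = 450 /M, k3 = 23.5 /M/h)
    target ⇌ isomer of the product (K4 = 4.4, k4 = 0.114 /h)
    solid nucleophile ⇌ nucleophile, rate k5*(cs5 - [nucleophile]) while solid is left; crystals form when [nucleophile] > cs5 (cs5 = 43 mM, k5 = 0.0725 /h)

- solid, in amounts per volume of the solution: solid nucleophile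
- at the start none of the solid nucleophile is in solution
- run time (alder): 25 h

- part of the electrophile that has reacted at the end, alder
- part of the electrophile that has reacted at the end, maple
- what raising the equivalents of free base from its lowest to its highest value here does to the part of the electrophile that has reacted (changes below 5 percentage points count as none) (no change / it falls / it rises)

Start from the solid. Dissolving into an empty solution for the whole time, it could bring in 14.2% of the electrophile charge, which is less than the solid charged, so solid stays present. The electrophile therefore stays near its charge, and it eats nucleophile in a pseudo-first-order way at 0.411 /h. That half-life of 1.7 h is shorter than the run, so feed and use soon balance. Free nucleophile then holds at 1.17% of the charge, and the reacted fraction grows by 0.00482 /h. Over the whole time that gives 12.0%, with the free base playing no part.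

The weak link is the assumption of full pace from the first hour, since the solution starts empty and acid set free turns some nucleophile into protonated nucleophile. Free base catches the acid with a half-life of 0.11 h, far shorter than the run, so as an estimate I set capture equal to making, with the free base as charged and the return of salt of the base to acid left out. On that estimate protonated nucleophile stands at 1.36 times the free form in alder and 0.905 times in maple. Both forms must fill up before the pace is reached, which I reckon at 4.88 h in alder and 3.94 h in maple. This filling time, one plus that ratio over the sum of the dissolving and eating constants, is what you take off the reading time. I commit to 9.70% for alder and 10.1% for maple, a gap of 0.45 percentage points, so the trend is no change.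

The forecast gives 8.6% and 9.5%, both lower than mine , and no change, holding that “More base only frees slightly more nucleophile from its protonated form”.

The simulation gives 9.07% for alder and 9.48% for maple, a change of 0.41 points, so the trend is no change. At 25.0 h alder holds 2.34% of the charge as protonated nucleophile beside 1.08% as nucleophile, a ratio of 2.16, which is higher than the 1.36 I reckoned. Take a neighbour of maple charged with 1.4 M of electrophile, its equivalents held. Its pace is 0.00208 /h and its filling time 1.24 h, which reckons to 4.94%, and that flask gives 4.84%.

(The numbers of this flask are assumed; the run is a simulation.)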